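**Plan**

- Ring numbering used throughout: C1 (OCH3), C2 (OH), C3 (CH3), C4 (hexaprenyl), C5 (OH), C6 (OCH3). The oxygens on C2 and C5 are para and both end as OH, and C1 and C6 both carry OCH3. A 4-methoxyphenol built from a carbene carbon (C2), a carbonyl ligand (C5) and a methyl/alkyl alkyne (C3, C4) therefore leads to the target whichever way the alkyne inserts.
- Retrosynthesis: the target is taken back to the para-quinone, then to the 4-methoxyphenol. The ring is cut at C2–C3, C4–C5 and C5–C6 into a trimethoxylated vinylcarbene of zerovalent chromium (C2, C1, C6), a skipped enyne (C3, C4, methyl and chain) and CO.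
- The enyne is cut at the propargylic C–C bond (propynyl Grignard plus hexaprenyl bromide) and at C12–C13 of the chain (farnesyl sulfone plus an ω-bromofarnesyl benzyl ether).
- Forward: C15 + C15 chain coupling, then the C3 alkyne cap, then the carbene complex. The only ring is closed in the benzannulation, and an oxidation/reduction pair sets the hydroquinone.
- Stereochemistry: the target has no stereocenter. Four E alkenes are bought with (2E,6E)-farnesol and (2E,6E)-farnesyl bromide; the fifth comes from E-selective SeO2 oxidation of the terminal isopropylidene group.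

Key step: step 10

Remark: (Z)-1,2-dimethoxyethene is taken as the purchased, isomerically pure Z enol ether, and its lithiation at the vinylic C–H is assumed to proceed with retention at −78 °C. The vinyl geometry is erased on aromatisation, so it does not affect the ring that is formed.

**Route**

Step 1
Reactants: 1 (2E,6E)-farnesol
Product: 2 benzyl (2E,6E)-3,7,11-trimethyldodeca-2,6,10-trienyl ether
Conditions: NaH, BnBr, Bu4NI (cat.), THF, 0 °C to rt
Reagents that add atoms: benzyl bromide, BrCc1ccccc1
Why: Williamson etherification of the primary allylic alkoxide should proceed by SN2 on benzyl bromide, and the benzyl ether withstands SeO2, PBr3 and the sulfonyl carbanion and leaves in the same operation as the sulfone in step 6.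

Step 2
Reactants: 2 benzyl (2E,6E)-farnesyl ether
Product: 3 (2E,6E,10E)-12-(benzyloxy)-2,6,10-trimethyldodeca-2,6,10-trien-1-ol
Conditions: SeO2 (cat.), t-BuOOH, salicylic acid (cat.), CH2Cl2, 0 °C to rt
Reagents that add atoms: tert-butyl hydroperoxide, CC(C)(C)OO
Why: Riley allylic oxidation (ene reaction, then [2,3]-sigmatropic shift) should hydroxylate the E-methyl group of the terminal isopropylidene unit, the most accessible trisubstituted alkene, which fixes that alkene as E, while the alkene next to the ether oxygen is deactivated.

Step 3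
Reactants: 3 the ω-hydroxy benzyl ether
Product: 4 benzyl (2E,6E,10E)-12-bromo-3,7,11-trimethyldodeca-2,6,10-trienyl ether
Conditions: PBr3, pyridine (cat.), Et2O, −10 to 0 °C
Reagents that add atoms: phosphorus tribromide, BrP(Br)Br
Why: Bromination of a primary allylic alcohol with PBr3 at low temperature is an SN2 displacement of the phosphite ester and should occur without allylic transposition or loss of E geometry.

Step 4
Reactants: 5 (2E,6E)-farnesyl bromide
Product: 6 (2E,6E)-3,7,11-trimethyldodeca-2,6,10-trienyl phenyl sulfone
Conditions: PhSO2Na, DMF, rt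
Reagents that add atoms: sodium benzenesulfinate, [Na+].[O-]S(=O)c1ccccc1
Why: SN2 S-alkylation of the sulfinate anion by the primary allylic bromide in a dipolar aprotic solvent gives the allylic sulfone with the alkene geometry untouched.

Step 5
Reactants: 6 farnesyl phenyl sulfone; 4 the ω-bromo benzyl ether
Product: 8 benzyl (2E,6E,10E,14E,18E)-3,7,11,15,19,23-hexamethyl-13-(phenylsulfonyl)tetracosa-2,6,10,14,18,22-hexaenyl ether (racemic at C13), via α-lithio farnesyl phenyl sulfone 7 (not isolated)
Conditions: n-BuLi, THF/DMPU, −78 °C; then 4, −78 to −20 °C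
Reagents that add atoms: none
Why: Alkylation of a sulfone-stabilised allylic carbanion (the sulfone coupling of Julia-type chain extensions) occurs at the α-carbon on the primary allylic bromide and forms the C12–C13 bond of the chain; the new stereocenter at C13 arises racemic and is removed in step 6.

Step 6
Reactants: 8 the C30 sulfone benzyl ether
Product: 9 (2E,6E,10E,14E,18E)-3,7,11,15,19,23-hexamethyltetracosa-2,6,10,14,18,22-hexaen-1-ol (all-E-hexaprenol)
Conditions: Li, EtNH2/THF, −78 °C; then H2O
Reagents that add atoms: none
Why: Dissolving-metal reduction of Benkeser type cleaves the allylic C–S bond and the benzylic C–O bond by electron transfer, and kinetic protonation of the allyl anion at its less substituted terminus at −78 °C should return the trisubstituted E alkene while erasing the C13 stereocenter.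

Step 7
Reactants: 9 all-E-hexaprenol
Product: 10 (2E,6E,10E,14E,18E)-1-bromo-3,7,11,15,19,23-hexamethyltetracosa-2,6,10,14,18,22-hexaene (all-E-hexaprenyl bromide)
Conditions: PBr3, pyridine (cat.), Et2O, −10 to 0 °C
Reagents that add atoms: phosphorus tribromide, BrP(Br)Br
Why: The same SN2 bromination of a primary allylic alcohol as in step 3 should apply; the bromide is used at once without chromatography.

Step 8
Reactants: 10 all-E-hexaprenyl bromide; 11 1-propynylmagnesium bromide
Product: 12 (5E,9E,13E,17E,21E)-6,10,14,18,22,26-hexamethylheptacosa-5,9,13,17,21,25-hexaen-2-yne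
Conditions: CuI (cat.), THF, 0 °C to rt
Reagents that add atoms: none
Why: Copper-catalysed coupling of an alkynyl Grignard reagent with a primary allylic bromide should take place at the unhindered CH2 terminus (SN2 rather than SN2′ at the fully substituted γ-carbon) and give the 1,4-enyne with the adjacent alkene still E.

Step 9
Reactants: 13 (Z)-1,2-dimethoxyethene; 14 chromium hexacarbonyl
Product: 17 pentacarbonyl[(Z)-1,2-dimethoxyvinyl(methoxy)carbene]chromium, via (Z)-1,2-dimethoxyvinyllithium 15 (not isolated), via lithium acylchromate 16 (not isolated)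
Conditions: t-BuLi, THF, −78 °C; Cr(CO)6, THF, −78 to 0 °C; then Me3OBF4, CH2Cl2, 0 °C
Reagents that add atoms: trimethyloxonium tetrafluoroborate, C[O+](C)C.F[B-](F)(F)F
Why: Fischer carbene synthesis, in which the vinylic C–H geminal to oxygen is lithiated with retention of the Z geometry, the vinyllithium adds to a carbonyl ligand of Cr(CO)6 and the hard acylate oxygen is methylated by the oxonium salt; working at −78 °C suppresses anti elimination of LiOMe from 15.

Step 10
Reactants: 17 the carbene complex; 12 the skipped enyne
Product: 19 2,3,4-trimethoxy-5-methyl-6-[(2E,6E,10E,14E,18E)-3,7,11,15,19,23-hexamethyltetracosa-2,6,10,14,18,22-hexaenyl]phenol, via tricarbonylchromium arene complex 18 (not isolated)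
Conditions: THF (dilute), 50 °C, Ar, slight excess of 17; then air, daylight, Et2O, rt
Reagents that add atoms: none
Why: Thermal loss of one CO from 17 opens a site on zerovalent chromium, the alkyne of 12 inserts into the Cr=C bond to give a vinylcarbene, a carbonyl ligand inserts to give the chromium-bound dienylketene, and ring closure followed by enolisation gives the arene as its Cr(CO)3 complex 18, which air and light demetalate. The closest known reaction type is the Dötz benzannulation of alkenyl(alkoxy)carbene chromium complexes with internal alkynes, including carbenes whose vinyl group is an enol ether. The single ring closes by thermal 6π electrocyclisation of the dienylketene onto the methoxy-bearing vinyl terminus (C5–C6) after the two insertions have made C2–C3 and C4–C5; the carbene supplies C2, C1 and C6 with all three methoxy groups, the alkyne supplies C3 and C4 with the methyl group and the chain, and CO becomes C5. No stereocenter is formed and the five E alkenes are remote spectators. The step needs chemoselectivity for the alkyne over six trisubstituted alkenes, which should hold because unactivated alkenes neither insert into nor are cyclopropanated by alkoxycarbene chromium complexes at 50 °C and the 1,4-enyne spacing offers no alkene at a distance from which the vinylcarbene could be trapped in a five- or six-membered ring; it also needs CO insertion to outrun cyclopentannulation, which chromium, an alkenyl carbene and THF favour. The expected regiochemistry places the CH2-bearing alkyne carbon next to the new C–OH, but either orientation of insertion leads to the same quinone in step 11.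

Step 11
Reactants: 19 the 4-methoxyphenol
Product: 20 2,3-dimethoxy-5-methyl-6-[(2E,6E,10E,14E,18E)-3,7,11,15,19,23-hexamethyltetracosa-2,6,10,14,18,22-hexaenyl]cyclohexa-2,5-diene-1,4-dione (ubiquinone-6)
Conditions: (NH4)2Ce(NO3)6, MeCN/H2O, 0 °C
Reagents that add atoms: water, O
Why: Oxidative demethylation of a 4-methoxyphenol by tetravalent cerium, in which two one-electron oxidations give the phenoxonium ion, water adds at the methoxy-bearing para carbon and methanol is lost to give the para-quinone, while the isolated trisubstituted alkenes should not be touched at 0 °C.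

Step 12
Reactants: 20 ubiquinone-6
Product: 21 ubiquinol-6
Conditions: Na2S2O4, Et2O/H2O (degassed), rt, Ar
Reagents that add atoms: none
Why: Dithionite reduction of a para-quinone to the hydroquinone is a fast two-electron transfer in a two-phase system that leaves the polyene chain alone; air is excluded because the ubiquinol reoxidises easily.

**Compound list**

1 | (2E,6E)-farnesol | OC/C=C(\C)CC/C=C(\C)CCC=C(C)C | starting material
2 | benzyl (2E,6E)-3,7,11-trimethyldodeca-2,6,10-trienyl ether | c1ccccc1COC/C=C(\C)CC/C=C(\C)CCC=C(C)C | intermediate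
3 | (2E,6E,10E)-12-(benzyloxy)-2,6,10-trimethyldodeca-2,6,10-trien-1-ol | c1ccccc1COC/C=C(\C)CC/C=C(\C)CC/C=C(\C)CO | intermediate
4 | benzyl (2E,6E,10E)-12-bromo-3,7,11-trimethyldodeca-2,6,10-trienyl ether | c1ccccc1COC/C=C(\C)CC/C=C(\C)CC/C=C(\C)CBr | intermediate
5 | (2E,6E)-farnesyl bromide | BrC/C=C(\C)CC/C=C(\C)CCC=C(C)C | starting material
6 | (2E,6E)-3,7,11-trimethyldodeca-2,6,10-trienyl phenyl sulfone | O=S(=O)(C/C=C(\C)CC/C=C(\C)CCC=C(C)C)c1ccccc1 | intermediate
7 | α-lithio farnesyl phenyl sulfone | [Li]C(/C=C(\C)CC/C=C(\C)CCC=C(C)C)S(=O)(=O)c1ccccc1 | intermediate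
8 | benzyl (2E,6E,10E,14E,18E)-3,7,11,15,19,23-hexamethyl-13-(phenylsulfonyl)tetracosa-2,6,10,14,18,22-hexaenyl ether, racemic at C13 | c1ccccc1COC/C=C(\C)CC/C=C(\C)CC/C=C(\C)CC(/C=C(\C)CC/C=C(\C)CCC=C(C)C)S(=O)(=O)c1ccccc1 | intermediate
9 | (2E,6E,10E,14E,18E)-3,7,11,15,19,23-hexamethyltetracosa-2,6,10,14,18,22-hexaen-1-ol (all-E-hexaprenol) | OC/C=C(\C)CC/C=C(\C)CC/C=C(\C)CC/C=C(\C)CC/C=C(\C)CCC=C(C)C | intermediate
10 | (2E,6E,10E,14E,18E)-1-bromo-3,7,11,15,19,23-hexamethyltetracosa-2,6,10,14,18,22-hexaene | BrC/C=C(\C)CC/C=C(\C)CC/C=C(\C)CC/C=C(\C)CC/C=C(\C)CCC=C(C)C | intermediate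
11 | 1-propynylmagnesium bromide | CC#C[Mg]Br | starting material
12 | (5E,9E,13E,17E,21E)-6,10,14,18,22,26-hexamethylheptacosa-5,9,13,17,21,25-hexaen-2-yne | CC#CC/C=C(\C)CC/C=C(\C)CC/C=C(\C)CC/C=C(\C)CC/C=C(\C)CCC=C(C)C | intermediate
13 | (Z)-1,2-dimethoxyethene | CO/C=C\OC | starting material
14 | chromium hexacarbonyl | O=C=[Cr](=C=O)(=C=O)(=C=O)(=C=O)=C=O | starting material
15 | (Z)-1,2-dimethoxyvinyllithium | [Li]/C(OC)=C/OC | intermediate
16 | lithium pentacarbonyl[(Z)-2,3-dimethoxyprop-2-enoyl]chromate | [Li+].[O-]C(/C(OC)=C/OC)=[Cr](=C=O)(=C=O)(=C=O)(=C=O)=C=O | intermediate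
17 | pentacarbonyl[(Z)-1,2-dimethoxyvinyl(methoxy)carbene]chromium | O=C=[Cr](=C=O)(=C=O)(=C=O)(=C=O)=C(OC)/C(OC)=C/OC | intermediate
18 | tricarbonyl(η6-arene)chromium complex of phenol 19 (written as arene plus Cr(CO)3 fragment) | COc1c(OC)c(OC)c(C)c(C/C=C(\C)CC/C=C(\C)CC/C=C(\C)CC/C=C(\C)CC/C=C(\C)CCC=C(C)C)c1O.O=C=[Cr](=C=O)=C=O | intermediate
19 | 2,3,4-trimethoxy-5-methyl-6-[(2E,6E,10E,14E,18E)-3,7,11,15,19,23-hexamethyltetracosa-2,6,10,14,18,22-hexaenyl]phenol | COc1c(OC)c(OC)c(C)c(C/C=C(\C)CC/C=C(\C)CC/C=C(\C)CC/C=C(\C)CC/C=C(\C)CCC=C(C)C)c1O | intermediate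
20 | ubiquinone-6 | COC1=C(OC)C(=O)C(C/C=C(\C)CC/C=C(\C)CC/C=C(\C)CC/C=C(\C)CC/C=C(\C)CCC=C(C)C)=C(C)C1=O | intermediate
21 | ubiquinol-6 | COc1c(O)c(C)c(C/C=C(\C)CC/C=C(\C)CC/C=C(\C)CC/C=C(\C)CC/C=C(\C)CCC=C(C)C)c(O)c1OC | target

**Step count**

Total: 12 steps. Longest linear sequence: 10 steps (1, 2, 3, 5, 6, 7, 8, 10, 11, 12, from farnesol 1).

**Steps most likely to fail**

Step 10. The vinylcarbene formed after alkyne insertion may be diverted before CO inserts. The electron-donating β-methoxy group can favour cyclopentannulation without CO, a second alkyne may insert, or the carbene ligand of 17 may be lost thermally before it meets the alkyne. The fallback reaches the same kind of dienylketene without chromium. Alkyne 12 is hydrozirconated with Cp2Zr(H)Cl in THF and the vinylzirconium is cleaved with I2 to give (2E,5E,9E,13E,17E,21E)-2-iodo-6,10,14,18,22,26-hexamethylheptacosa-2,5,9,13,17,21,25-heptaene F1. Iodine–lithium exchange (t-BuLi, Et2O, −78 °C) and addition to commercial dimethyl squarate give 4-hydroxy-2,3-dimethoxy-4-[(2E,5E,9E,13E,17E,21E)-6,10,14,18,22,26-hexamethylheptacosa-2,5,9,13,17,21,25-heptaen-2-yl]cyclobut-2-en-1-one F2. Heating F2 in p-xylene at reflux under argon should open the four-membered ring to the dienylketene, which closes by 6π electrocyclisation and tautomerises to the hydroquinone. This returns to the route at 21, passing by 19 and 20. Because the squarate is symmetric, either regiochemistry of hydrozirconation converges on the same product.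

Step 9. In 15 the lithium and the β-methoxy group are trans, so anti elimination of lithium methoxide can compete on warming, before the vinyllithium has added to the sparingly soluble Cr(CO)6; residual t-BuLi may also attack Cr(CO)6. The fallback changes the vinyl anion to one that cannot eliminate in an anti sense. It sets out from 14 and uses (E)-1,2-dimethoxyethene F3 in place of 13. Lithiation gives (E)-1,2-dimethoxyvinyllithium F4, in which lithium is syn to the β-methoxy group. Addition to Cr(CO)6 gives lithium pentacarbonyl[(E)-2,3-dimethoxyprop-2-enoyl]chromate F5, and O-methylation with Me3OBF4 gives pentacarbonyl[(E)-1,2-dimethoxyvinyl(methoxy)carbene]chromium F6. Benzannulation of F6 with 12 under the conditions of step 10 returns to the route at 19, since the β-carbon loses its geometry on aromatisation.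

Step 6. Cleavage of the allylic C–S bond passes through a delocalised allyl anion, so protonation at the tertiary terminus (double-bond migration), E/Z erosion at the C14 alkene or over-reduction can lower the isomeric purity of the chain. The fallback separates the two cleavages and uses a hydride instead of an electron-transfer reduction. It sets out from 8. PdCl2(dppp) (cat., a divalent palladium precatalyst) with LiBHEt3 in THF at 0 °C should deliver hydride through a π-allyl palladium hydride to the less substituted terminus and give benzyl (2E,6E,10E,14E,18E)-3,7,11,15,19,23-hexamethyltetracosa-2,6,10,14,18,22-hexaenyl ether F7. The benzyl ether is then cleaved with LiC10H8 (lithium naphthalenide) in THF at −25 °C, which returns to the route at 9.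

**Further compounds**

F1 | step 10 | (2E,5E,9E,13E,17E,21E)-2-iodo-6,10,14,18,22,26-hexamethylheptacosa-2,5,9,13,17,21,25-heptaene | C/C(I)=C\C/C=C(\C)CC/C=C(\C)CC/C=C(\C)CC/C=C(\C)CC/C=C(\C)CCC=C(C)C
F2 | step 10 | 4-hydroxy-2,3-dimethoxy-4-[(2E,5E,9E,13E,17E,21E)-6,10,14,18,22,26-hexamethylheptacosa-2,5,9,13,17,21,25-heptaen-2-yl]cyclobut-2-en-1-one (racemic) | COC1=C(OC)C(O)(/C(C)=C/C/C=C(\C)CC/C=C(\C)CC/C=C(\C)CC/C=C(\C)CC/C=C(\C)CCC=C(C)C)C1=O
F3 | step 9 | (E)-1,2-dimethoxyethene (purchased) | CO/C=C/OC
F4 | step 9 | (E)-1,2-dimethoxyvinyllithium | [Li]/C(OC)=C\OC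
F5 | step 9 | lithium pentacarbonyl[(E)-2,3-dimethoxyprop-2-enoyl]chromate | [Li+].[O-]C(/C(OC)=C\OC)=[Cr](=C=O)(=C=O)(=C=O)(=C=O)=C=O
F6 | step 9 | pentacarbonyl[(E)-1,2-dimethoxyvinyl(methoxy)carbene]chromium | O=C=[Cr](=C=O)(=C=O)(=C=O)(=C=O)=C(OC)/C(OC)=C\OC
F7 | step 6 | benzyl (2E,6E,10E,14E,18E)-3,7,11,15,19,23-hexamethyltetracosa-2,6,10,14,18,22-hexaenyl ether | c1ccccc1COC/C=C(\C)CC/C=C(\C)CC/C=C(\C)CC/C=C(\C)CC/C=C(\C)CCC=C(C)C
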